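## Retrosynthetic overview

1. Last bond: the C8–O ester, made by acylating the 8β-alcohol with (2S,3R)-2,3-dimethyloxirane-2-carboxylic acid (from tiglyl alcohol by Sharpless epoxidation and oxidation).
2. Ten-membered carbocycle (C6–C7) and γ-lactone (O6–C12) in one flask: intramolecular Nozaki–Hiyama allylation/lactonization of a (2Z,4Z)-dienal carrying a 2-(bromomethyl)enoate. Ring order: C1/C10 oxirane first, carbocycle second, lactone third, side-chain oxirane attached last.
3. Z,Z-diene: Sonogashira coupling of an epoxy alkyne with (Z)-3-iodobut-2-enal, then cis-semihydrogenation. Bromomethyl enoate: Baylis–Hillman reaction and SN2′ bromination.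
4. Key disconnection, the C8–O bond: direct enamine-catalysed α-silyloxylation of the C7 aldehyde with a bis(silyl) peroxide (new). It sets C8 and delivers the oxygen as a silyl ether that cannot leave during the allylmetal step (an acyloxy group there would be lost by 1,4-elimination).
5. The C7 aldehyde comes from geraniol: Sharpless epoxidation (sets C1 and C10), alkyne homologation, ozonolysis.

Assumption: germacrane numbering (C1–C15; C1/C10 oxirane, C6 lactone carbinol, C7 ring-fusion carbon, C8 ester carbinol) and the usual α/β convention are used, and (E)-2-methylbut-2-en-1-ol is taken as a catalogue chemical.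

## Route

Step 1
Reactants: 1 geraniol
Product: 2 [(2R,3R)-3-methyl-3-(4-methylpent-3-en-1-yl)oxiran-2-yl]methanol
Conditions: Ti(OiPr)4 (5 mol%), D-(−)-diethyl tartrate (7 mol%), t-BuOOH, 4 Å MS, CH2Cl2, −20 °C
Reagents that add atoms: tert-butyl hydroperoxide, CC(C)(C)OO
Why: Sharpless asymmetric epoxidation; the allylic hydroxyl binds the titanium tartrate so only the 2,3-alkene reacts, and D-(−)-tartrate gives the (2R,3R)-epoxide (trans, from the E-alkene), which becomes C1 and C10 of the target.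

Step 2
Reactants: 2 [(2R,3R)-3-methyl-3-(4-methylpent-3-en-1-yl)oxiran-2-yl]methanol
Product: 3 (2S,3R)-3-methyl-3-(4-methylpent-3-en-1-yl)oxirane-2-carbaldehyde
Conditions: TEMPO (10 mol%), PhI(OAc)2, CH2Cl2, rt
Reagents that add atoms: none
Why: TEMPO/oxoammonium oxidation of a primary alcohol stops at the aldehyde and leaves the oxirane and the alkene alone; no stereocentre is touched (the descriptor change at C2 is only a priority change).

Step 3
Reactants: 3 (2S,3R)-3-methyl-3-(4-methylpent-3-en-1-yl)oxirane-2-carbaldehyde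
Product: 4 (2R,3R)-3-ethynyl-2-methyl-2-(4-methylpent-3-en-1-yl)oxirane
Conditions: dimethyl (1-diazo-2-oxopropyl)phosphonate, K2CO3, MeOH, 0 °C → rt
Reagents that add atoms: dimethyl (1-diazo-2-oxopropyl)phosphonate, CC(=O)C(=[N+]=[N-])P(=O)(OC)OC
Why: Seyferth–Gilbert homologation with the Ohira–Bestmann reagent; the diazomethylphosphonate anion adds to the aldehyde, and loss of phosphate and N2 with a 1,2-shift gives the terminal alkyne (C2≡C3) under conditions too mild to open or epimerise the oxirane.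

Step 4
Reactants: 4 (2R,3R)-3-ethynyl-2-methyl-2-(4-methylpent-3-en-1-yl)oxirane
Product: 6 3-[(2R,3R)-3-ethynyl-2-methyloxiran-2-yl]propanal, via ozonide 5 (not isolated)
Conditions: O3, CH2Cl2, −78 °C; then PPh3, −78 °C → rt
Reagents that add atoms: ozone, [O-][O+]=O
Why: Ozonolysis with reductive work-up; the electron-rich trisubstituted alkene reacts far faster than the terminal alkyne, unmasking the C7 aldehyde without touching the stereocentres.

Step 5
Reactants: 7 chlorotriethylsilane (2 equiv per H2O2)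
Product: 8 bis(triethylsilyl) peroxide
Conditions: DABCO·2H2O2, DABCO, CH2Cl2, 0 °C
Reagents that add atoms: hydrogen peroxide, OO; chlorotriethylsilane, CC[Si](Cl)(CC)CC
Why: Double O-silylation of hydrogen peroxide by nucleophilic substitution at silicon, the standard way to make bis(silyl) peroxides; two molecules of 7 are consumed per molecule of H2O2 (2 Et3SiCl + H2O2 → Et3SiOOSiEt3 + 2 HCl, the HCl being taken up by DABCO).

Step 6
Reactants: 6 3-[(2R,3R)-3-ethynyl-2-methyloxiran-2-yl]propanal; 8 bis(triethylsilyl) peroxide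
Product: 9 (2R)-3-[(2R,3R)-3-ethynyl-2-methyloxiran-2-yl]-2-[(triethylsilyl)oxy]propanal
Conditions: (R)-2-(triphenylmethyl)pyrrolidine (10 mol%), PhCO2H (10 mol%), 8 (1.2 equiv), THF, 0 °C → rt
Reagents that add atoms: none
Why: Proposed new method: the amine condenses with 6 to the (E)-enamine, whose nucleophilic carbon attacks the weak O–O bond of 8 in an SN2-type displacement at oxygen (silanolate leaves and is protonated by the acid co-catalyst), and hydrolysis of the α-silyloxy iminium ion releases 9 and the catalyst; the trityl group blocks one enamine face, so the (R)-catalyst should deliver oxygen to the open face and give the (R)-C8 centre, already protected as a silyl ether; the closest known reaction types are the enamine-catalysed asymmetric α-benzoyloxylation of aldehydes with dibenzoyl peroxide and the α-hydroxylation of lithium enolates with bis(trimethylsilyl) peroxide.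

Step 7
Reactants: 9 (2R)-3-[(2R,3R)-3-ethynyl-2-methyloxiran-2-yl]-2-[(triethylsilyl)oxy]propanal; 10 methyl acrylate
Product: 11 methyl (3RS,4R)-5-[(2R,3R)-3-ethynyl-2-methyloxiran-2-yl]-3-hydroxy-2-methylidene-4-[(triethylsilyl)oxy]pentanoate
Conditions: DABCO (0.5 equiv), methyl acrylate (neat, 10 equiv), rt
Reagents that add atoms: none
Why: Morita–Baylis–Hillman reaction forms C7–C11; the new C7 carbinol centre arises as a mixture that does not matter because step 12 erases it, and the α-silyloxy aldehyde is not expected to epimerise at C8 under tertiary-amine conditions.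

Step 8
Reactants: 12 but-2-yn-1-ol
Product: 14 (Z)-3-iodobut-2-en-1-ol, via alkenylaluminate 13 (not isolated)
Conditions: NaAlH2(OCH2CH2OMe)2, THF, 0 °C → rt; then I2, THF, −78 → 0 °C
Reagents that add atoms: iodine, II
Why: Hydroxyl-directed trans-hydroalumination puts aluminium on C3 cis to the CH2O group, and iodinolysis with retention gives the (Z)-vinyl iodide, which carries the C4=C5 geometry of the target.

Step 9
Reactants: 14 (Z)-3-iodobut-2-en-1-ol
Product: 15 (Z)-3-iodobut-2-enal
Conditions: MnO2, CH2Cl2, rt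
Reagents that add atoms: none
Why: Neutral allylic oxidation with MnO2 gives the enal without Z/E isomerisation; it is used at once.

Step 10
Reactants: 11 methyl (3RS,4R)-5-[(2R,3R)-3-ethynyl-2-methyloxiran-2-yl]-3-hydroxy-2-methylidene-4-[(triethylsilyl)oxy]pentanoate; 15 (Z)-3-iodobut-2-enal
Product: 16 methyl (3RS,4R)-3-hydroxy-2-methylidene-5-{(2R,3R)-2-methyl-3-[(3Z)-3-methyl-5-oxopent-3-en-1-yn-1-yl]oxiran-2-yl}-4-[(triethylsilyl)oxy]pentanoate
Conditions: Pd(PPh3)2Cl2 (3 mol%), CuI (6 mol%), Et3N, THF, 0 °C → rt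
Reagents that add atoms: none
Why: Sonogashira coupling forms C3–C4 with retention of the vinyl iodide geometry; zerovalent palladium inserts into the C–I bond much faster than it ionises the propargylic oxirane at room temperature.

Step 11
Reactants: 16 methyl (3RS,4R)-3-hydroxy-2-methylidene-5-{(2R,3R)-2-methyl-3-[(3Z)-3-methyl-5-oxopent-3-en-1-yn-1-yl]oxiran-2-yl}-4-[(triethylsilyl)oxy]pentanoate
Product: 17 methyl (3RS,4R)-3-hydroxy-2-methylidene-5-{(2R,3R)-2-methyl-3-[(1Z,3Z)-3-methyl-5-oxopenta-1,3-dien-1-yl]oxiran-2-yl}-4-[(triethylsilyl)oxy]pentanoate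
Conditions: H2 (1 atm, 1 equiv), Pd/CaCO3 poisoned with Pb(OAc)2, quinoline, EtOAc/hexane, rt
Reagents that add atoms: none
Why: Lindlar semihydrogenation adds H2 syn to the conjugated alkyne and sets the 2Z alkene; the poisoned catalyst should spare the acrylate and trisubstituted alkenes and the oxirane, and the electron-poor dienal keeps the dienyl oxirane from ionising.

Step 12
Reactants: 17 methyl (3RS,4R)-3-hydroxy-2-methylidene-5-{(2R,3R)-2-methyl-3-[(1Z,3Z)-3-methyl-5-oxopenta-1,3-dien-1-yl]oxiran-2-yl}-4-[(triethylsilyl)oxy]pentanoate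
Product: 18 methyl (2Z,4R)-2-(bromomethyl)-5-{(2R,3R)-2-methyl-3-[(1Z,3Z)-3-methyl-5-oxopenta-1,3-dien-1-yl]oxiran-2-yl}-4-[(triethylsilyl)oxy]pent-2-enoate
Conditions: NBS, Me2S, CH2Cl2, −20 → 0 °C
Reagents that add atoms: N-bromosuccinimide, O=C1CCC(=O)N1Br
Why: SN2′ bromination of the Baylis–Hillman alcohol through its alkoxysulfonium salt (Corey–Kim reagent); bromide attacks the terminal methylene, the C7 carbinol centre is erased and the conjugated (Z)-enoate forms, under neutral conditions that spare silyl ether, dienal and oxirane.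

Step 13
Reactants: 18 methyl (2Z,4R)-2-(bromomethyl)-5-{(2R,3R)-2-methyl-3-[(1Z,3Z)-3-methyl-5-oxopenta-1,3-dien-1-yl]oxiran-2-yl}-4-[(triethylsilyl)oxy]pent-2-enoate
Product: 20 (1R,6R,7S,8R,10R)-1β,10α-epoxy-8β-[(triethylsilyl)oxy]germacra-2Z,4Z,11(13)-trien-12,6α-olide, via hydroxy ester 19 (not isolated)
Conditions: CrCl2 (6 equiv), THF, rt, 2 mM (slow addition); aqueous work-up
Reagents that add atoms: none
Why: Intramolecular Nozaki–Hiyama allylation; CrCl2 turns the allylic bromide into an allylchromium species (trivalent chromium) that adds through its γ-carbon (C7) to the aldehyde carbon (C6); the tether that links C5 and C8 in the forming ten-membered ring is expected to enforce the transition-state geometry leading to the 6,7-trans adduct (open-chain reagents of this kind favour the cis series, so this rests on macrocyclic control), and the C7 face is expected to follow from the adjacent C8 silyloxy centre; the chromium alkoxide then closes the γ-lactone on the methyl ester, the silyl ether does not leave from the allylmetal, and no charge develops at C6 that could open the dienyl oxirane.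

Step 14
Reactants: 20 (1R,6R,7S,8R,10R)-1β,10α-epoxy-8β-[(triethylsilyl)oxy]germacra-2Z,4Z,11(13)-trien-12,6α-olide
Product: 21 (1R,6R,7R,8R,10R)-1β,10α-epoxy-8β-hydroxygermacra-2Z,4Z,11(13)-trien-12,6α-olide
Conditions: TBAF, AcOH (1:1), THF, 0 °C
Reagents that add atoms: none
Why: Fluoride-mediated desilylation; buffering with acetic acid avoids a free alkoxide that could translactonize or add to the methylene lactone, and avoids acid strong enough to open the dienyl oxirane (the C7 descriptor changes from S to R only through the priority change).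

Step 15
Reactants: 22 (E)-2-methylbut-2-en-1-ol
Product: 23 [(2R,3R)-2,3-dimethyloxiran-2-yl]methanol
Conditions: Ti(OiPr)4 (10 mol%), D-(−)-diethyl tartrate (12 mol%), t-BuOOH, 4 Å MS, CH2Cl2, −20 °C
Reagents that add atoms: tert-butyl hydroperoxide, CC(C)(C)OO
Why: Sharpless asymmetric epoxidation; D-(−)-tartrate gives the (2R,3R)-epoxy alcohol, with the two methyl groups cis as in the side chain.

Step 16
Reactants: 23 [(2R,3R)-2,3-dimethyloxiran-2-yl]methanol
Product: 24 (2S,3R)-2,3-dimethyloxirane-2-carboxylic acid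
Conditions: RuCl3 (2 mol%), NaIO4, MeCN/EtOAc/H2O, 0 °C → rt
Reagents that add atoms: sodium periodate, [Na+].[O-]I(=O)(=O)=O
Why: RuO4-catalysed oxidation of the primary alcohol to the acid leaves the oxirane intact; the C2 descriptor changes to S only through the priority change.

Step 17
Reactants: 21 (1R,6R,7R,8R,10R)-1β,10α-epoxy-8β-hydroxygermacra-2Z,4Z,11(13)-trien-12,6α-olide; 24 (2S,3R)-2,3-dimethyloxirane-2-carboxylic acid
Product: 25 (1R,6R,7R,8R,10R)-1β,10α-epoxy-8β-{[(2S,3R)-2,3-dimethyloxirane-2-carbonyl]oxy}germacra-2Z,4Z,11(13)-trien-12,6α-olide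
Conditions: DCC, DMAP (10 mol%), CH2Cl2, 0 °C → rt
Reagents that add atoms: none
Why: Steglich esterification forms the C8–O acyl bond with retention at C8 under near-neutral conditions tolerated by both oxiranes and the methylene lactone.

## Compound list

1 | geraniol | CC(C)=CCC/C(C)=C/CO | starting material
2 | [(2R,3R)-3-methyl-3-(4-methylpent-3-en-1-yl)oxiran-2-yl]methanol | OC[C@H]1O[C@]1(C)CCC=C(C)C | intermediate
3 | (2S,3R)-3-methyl-3-(4-methylpent-3-en-1-yl)oxirane-2-carbaldehyde | O=C[C@H]1O[C@]1(C)CCC=C(C)C | intermediate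
4 | (2R,3R)-3-ethynyl-2-methyl-2-(4-methylpent-3-en-1-yl)oxirane | C#C[C@H]1O[C@]1(C)CCC=C(C)C | intermediate
5 | 3-{2-[(2R,3R)-3-ethynyl-2-methyloxiran-2-yl]ethyl}-5,5-dimethyl-1,2,4-trioxolane (ozonide, epimers at the trioxolane carbon) | C#C[C@H]1O[C@]1(C)CCC2OOC(C)(C)O2 | intermediate (not isolated)
6 | 3-[(2R,3R)-3-ethynyl-2-methyloxiran-2-yl]propanal | C#C[C@H]1O[C@]1(C)CCC=O | intermediate
7 | chlorotriethylsilane | CC[Si](Cl)(CC)CC | starting material
8 | bis(triethylsilyl) peroxide | CC[Si](CC)(CC)OO[Si](CC)(CC)CC | intermediate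
9 | (2R)-3-[(2R,3R)-3-ethynyl-2-methyloxiran-2-yl]-2-[(triethylsilyl)oxy]propanal | C#C[C@H]1O[C@]1(C)C[C@H](C=O)O[Si](CC)(CC)CC | intermediate
10 | methyl acrylate | C=CC(=O)OC | starting material
11 | methyl (3RS,4R)-5-[(2R,3R)-3-ethynyl-2-methyloxiran-2-yl]-3-hydroxy-2-methylidene-4-[(triethylsilyl)oxy]pentanoate | C#C[C@H]1O[C@]1(C)C[C@H](C(O)C(=C)C(=O)OC)O[Si](CC)(CC)CC | intermediate
12 | but-2-yn-1-ol | CC#CCO | starting material
13 | sodium 2,2-bis(2-methoxyethoxy)-3-methyl-2,5-dihydro-1,2-oxaluminol-2-uide (cyclic Z-alkenylaluminate) | [Na+].CC1=CCO[Al-]1(OCCOC)OCCOC | intermediate (not isolated)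
14 | (Z)-3-iodobut-2-en-1-ol | C/C(I)=C/CO | intermediate
15 | (Z)-3-iodobut-2-enal | C/C(I)=C/C=O | intermediate
16 | methyl (3RS,4R)-3-hydroxy-2-methylidene-5-{(2R,3R)-2-methyl-3-[(3Z)-3-methyl-5-oxopent-3-en-1-yn-1-yl]oxiran-2-yl}-4-[(triethylsilyl)oxy]pentanoate | O=C/C=C(C)\C#C[C@H]1O[C@]1(C)C[C@H](C(O)C(=C)C(=O)OC)O[Si](CC)(CC)CC | intermediate
17 | methyl (3RS,4R)-3-hydroxy-2-methylidene-5-{(2R,3R)-2-methyl-3-[(1Z,3Z)-3-methyl-5-oxopenta-1,3-dien-1-yl]oxiran-2-yl}-4-[(triethylsilyl)oxy]pentanoate | O=C/C=C(C)\C=C/[C@H]1O[C@]1(C)C[C@H](C(O)C(=C)C(=O)OC)O[Si](CC)(CC)CC | intermediate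
18 | methyl (2Z,4R)-2-(bromomethyl)-5-{(2R,3R)-2-methyl-3-[(1Z,3Z)-3-methyl-5-oxopenta-1,3-dien-1-yl]oxiran-2-yl}-4-[(triethylsilyl)oxy]pent-2-enoate | O=C/C=C(C)\C=C/[C@H]1O[C@]1(C)C[C@H](/C=C(\CBr)C(=O)OC)O[Si](CC)(CC)CC | intermediate
19 | methyl (1R,6R,7S,8R,10R)-1β,10α-epoxy-6α-hydroxy-8β-[(triethylsilyl)oxy]germacra-2Z,4Z,11(13)-trien-12-oate | C=C(C(=O)OC)[C@H]1[C@H](O)/C=C(C)\C=C/[C@H]2O[C@]2(C)C[C@H]1O[Si](CC)(CC)CC | intermediate (not isolated)
20 | (1R,6R,7S,8R,10R)-1β,10α-epoxy-8β-[(triethylsilyl)oxy]germacra-2Z,4Z,11(13)-trien-12,6α-olide | C=C1C(=O)O[C@@H]2/C=C(C)\C=C/[C@H]3O[C@]3(C)C[C@@H](O[Si](CC)(CC)CC)[C@@H]12 | intermediate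
21 | (1R,6R,7R,8R,10R)-1β,10α-epoxy-8β-hydroxygermacra-2Z,4Z,11(13)-trien-12,6α-olide | C=C1C(=O)O[C@@H]2/C=C(C)\C=C/[C@H]3O[C@]3(C)C[C@@H](O)[C@@H]12 | intermediate
22 | (E)-2-methylbut-2-en-1-ol | C/C=C(\C)CO | starting material
23 | [(2R,3R)-2,3-dimethyloxiran-2-yl]methanol | OC[C@@]1(C)O[C@@H]1C | intermediate
24 | (2S,3R)-2,3-dimethyloxirane-2-carboxylic acid | OC(=O)[C@@]1(C)O[C@@H]1C | intermediate
25 | (1R,6R,7R,8R,10R)-1β,10α-epoxy-8β-{[(2S,3R)-2,3-dimethyloxirane-2-carbonyl]oxy}germacra-2Z,4Z,11(13)-trien-12,6α-olide | C=C1C(=O)O[C@@H]2/C=C(C)\C=C/[C@H]3O[C@]3(C)C[C@@H](OC(=O)[C@@]3(C)O[C@@H]3C)[C@@H]12 | target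

## Step count and risks

Total step count: 17. Longest linear sequence: 12 steps from geraniol (steps 1, 2, 3, 4, 6, 7, 10, 11, 12, 13, 14, 17).

The three steps most likely to fail:

Step 6 (the new α-silyloxylation). The silyl peroxide may be too weak an electrophile for the enamine, or the catalyst may be silylated or oxidised. The fallback uses known chemistry, sets out from 6 and comes back at 9. L-Proline-catalysed α-aminoxylation of 6 with nitrosobenzene, followed by NaBH4 in the same flask, gives (2R)-2-(anilinooxy)-3-[(2R,3R)-3-ethynyl-2-methyloxiran-2-yl]propan-1-ol F1. Cleavage of the N–O bond with Zn in AcOH/THF at 0 °C gives (2R)-3-[(2R,3R)-3-ethynyl-2-methyloxiran-2-yl]propane-1,2-diol F2. Silylation with Et3SiCl and imidazole gives (2R,3R)-2-{(2R)-2,3-bis[(triethylsilyl)oxy]propyl}-3-ethynyl-2-methyloxirane F3. Swern oxidation, which selectively converts a primary triethylsilyl ether into the aldehyde, then returns 9.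

Step 11 (semihydrogenation). Over-reduction, reduction of the acrylate or loss of Z geometry are possible. The fallback builds the diene by cross-coupling instead; it sets out from 11 and comes back at 17, bypassing 16. Rhodium-catalysed trans-hydroboration of the terminal alkyne of 11 ([Rh(cod)Cl]2, P(i-Pr)3, Et3N, pinacolborane) gives methyl (3RS,4R)-3-hydroxy-2-methylidene-5-{(2R,3R)-2-methyl-3-[(Z)-2-(4,4,5,5-tetramethyl-1,3,2-dioxaborolan-2-yl)ethenyl]oxiran-2-yl}-4-[(triethylsilyl)oxy]pentanoate F4. Suzuki–Miyaura coupling of this boronate with 15 (Pd(PPh3)4, Cs2CO3, THF/H2O) proceeds with retention at both alkenes and gives 17 directly.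

Step 13 (macrocyclisation). Oligomerisation, the 6,7-cis series or the wrong C7 face is possible; the stereochemical outcome is an expectation, not a certainty. The fallback forms the lactone intermolecularly and closes the ring at C3–C4; it sets out from 11 and comes back at 20. NBS/Me2S converts 11 into methyl (2Z,4R)-2-(bromomethyl)-5-[(2R,3R)-3-ethynyl-2-methyloxiran-2-yl]-4-[(triethylsilyl)oxy]pent-2-enoate F5. CrCl2-mediated allylation of 15 with this bromide, followed by lactonization, gives a mixture of lactone diastereomers that is separated by chromatography at this open-chain stage. Open-chain reagents of this kind tend to favour 4,5-cis lactones, so the isomer needed may be the minor one; it is the 4,5-trans lactone 4-{(1R)-2-[(2R,3R)-3-ethynyl-2-methyloxiran-2-yl]-1-[(triethylsilyl)oxy]ethyl}-5-[(Z)-2-iodoprop-1-en-1-yl]-3-methylideneoxolan-2-one F6 (ring stereocentres as in 20). Rhodium-catalysed trans-hydroboration of its terminal alkyne with pinacolborane gives the corresponding (Z)-alkenylboronate, 5-[(Z)-2-iodoprop-1-en-1-yl]-3-methylidene-4-{(1R)-2-{(2R,3R)-2-methyl-3-[(Z)-2-(4,4,5,5-tetramethyl-1,3,2-dioxaborolan-2-yl)ethenyl]oxiran-2-yl}-1-[(triethylsilyl)oxy]ethyl}oxolan-2-one F7. Intramolecular Suzuki–Miyaura coupling (Pd(PPh3)4, Cs2CO3, THF/H2O, high dilution) returns 20.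

Further compounds

F1 | step 6 | (2R)-2-(anilinooxy)-3-[(2R,3R)-3-ethynyl-2-methyloxiran-2-yl]propan-1-ol | C#C[C@H]1O[C@]1(C)C[C@H](CO)ONc1ccccc1
F2 | step 6 | (2R)-3-[(2R,3R)-3-ethynyl-2-methyloxiran-2-yl]propane-1,2-diol | C#C[C@H]1O[C@]1(C)C[C@H](CO)O
F3 | step 6 | (2R,3R)-2-{(2R)-2,3-bis[(triethylsilyl)oxy]propyl}-3-ethynyl-2-methyloxirane | C#C[C@H]1O[C@]1(C)C[C@H](CO[Si](CC)(CC)CC)O[Si](CC)(CC)CC
F4 | step 11 | methyl (3RS,4R)-3-hydroxy-2-methylidene-5-{(2R,3R)-2-methyl-3-[(Z)-2-(4,4,5,5-tetramethyl-1,3,2-dioxaborolan-2-yl)ethenyl]oxiran-2-yl}-4-[(triethylsilyl)oxy]pentanoate | CC1(C)OB(/C=C\[C@H]2O[C@]2(C)C[C@H](C(O)C(=C)C(=O)OC)O[Si](CC)(CC)CC)OC1(C)C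
F5 | step 13 | methyl (2Z,4R)-2-(bromomethyl)-5-[(2R,3R)-3-ethynyl-2-methyloxiran-2-yl]-4-[(triethylsilyl)oxy]pent-2-enoate | C#C[C@H]1O[C@]1(C)C[C@H](/C=C(\CBr)C(=O)OC)O[Si](CC)(CC)CC
F6 | step 13 | 4-{(1R)-2-[(2R,3R)-3-ethynyl-2-methyloxiran-2-yl]-1-[(triethylsilyl)oxy]ethyl}-5-[(Z)-2-iodoprop-1-en-1-yl]-3-methylideneoxolan-2-one (4,5-trans, ring stereocentres as in 20) | C=C1C(=O)O[C@H](/C=C(C)\I)[C@H]1[C@@H](C[C@@]2(C)O[C@@H]2C#C)O[Si](CC)(CC)CC
F7 | step 13 | 5-[(Z)-2-iodoprop-1-en-1-yl]-3-methylidene-4-{(1R)-2-{(2R,3R)-2-methyl-3-[(Z)-2-(4,4,5,5-tetramethyl-1,3,2-dioxaborolan-2-yl)ethenyl]oxiran-2-yl}-1-[(triethylsilyl)oxy]ethyl}oxolan-2-one (4,5-trans, ring stereocentres as in 20) | C=C1C(=O)O[C@H](/C=C(C)\I)[C@H]1[C@@H](C[C@@]2(C)O[C@@H]2/C=C\B3OC(C)(C)C(C)(C)O3)O[Si](CC)(CC)CC
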